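**Retrosynthetic overview**

1. Target 22 ⇐ fluoride-labile ester 21 ⇐ intramolecular Diels–Alder reaction of the acyclic tetraenone 20. The cyclohexene and the cyclopentanone close together in this one step, which is the last C–C bond-forming event.
2. 20 ⇐ C6–C7 bond (C3–C3a of the target) between α-chloroketone 8, used as an α-keto cation (enolonium) equivalent, and trienylzinc 19. This nickel-catalysed enantioconvergent coupling joins two carbons that are both normally nucleophilic and sets C3.
3. 8 ⇐ vinylogous Mukaiyama aldol of silyl dienolate 4 with (R)-2-chloropropanal 6, then oxidation. The chlorine stereocenter relays the configuration of C1 and is erased afterwards.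
4. 19 ⇐ trienyl iodide 17 ⇐ prop-2-yn-1-ol by carboalumination/iodination, Wittig and Horner–Wadsworth–Emmons chain extension.

Assumption: the bicyclic core is numbered C1 (CHEt), C2 (C=O), C3 (CHMe), C3a, C4 (CMe), C5 (=CH), C6 (C(Et)(styryl)), C7 (C(Et)(CO2H)), C7a; with these locants the target is (1S,3S,3aR,6S,7R,7aR).

**Route**

Step 1
Reactants: 1 (E)-2-ethylhex-2-enoic acid; 2 2-(trimethylsilyl)ethanol
Product: 3 2-(trimethylsilyl)ethyl (E)-2-ethylhex-2-enoate
Conditions: DCC, DMAP (cat.), CH2Cl2, 0 °C to rt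
Reagents that add atoms: none
Why: Steglich esterification; the 2-(trimethylsilyl)ethyl ester is chosen because fluoride removes it later without attack at the very hindered quaternary carboxyl, and no stereocenter is formed.

Step 2
Reactants: 3 2-(trimethylsilyl)ethyl (E)-2-ethylhex-2-enoate
Product: 4 (3E)-2-ethyl-1-[2-(trimethylsilyl)ethoxy]-1-(trimethylsilyloxy)hexa-1,3-diene
Conditions: LiN(iPr)2, DMPU, THF, −78 °C; Me3SiCl
Reagents that add atoms: chlorotrimethylsilane C[Si](C)(C)Cl
Why: Kinetic γ-deprotonation of the enoate and O-silylation give the vinylogous silyl ketene acetal (extended enolate) needed for a vinylogous Mukaiyama aldol; the new C3=C4 bond forms E and no stereocenter is created.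

Step 3
Reactants: 5 propanal
Product: 6 (R)-2-chloropropanal
Conditions: NCS, 2,5-diphenylpyrrolidine (10 mol%, the antipode that gives the R aldehyde), CH2Cl2, 0 °C; silica plug, solution used at once
Reagents that add atoms: N-chlorosuccinimide O=C1CCC(=O)N1Cl
Why: Enamine-catalysed electrophilic α-chlorination in which the C2-symmetric pyrrolidine shields one enamine face and sets the R chlorine-bearing center, which serves only as a temporary control element.

Step 4
Reactants: 4 (3E)-2-ethyl-1-[2-(trimethylsilyl)ethoxy]-1-(trimethylsilyloxy)hexa-1,3-diene; 6 (R)-2-chloropropanal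
Product: 7 2-(trimethylsilyl)ethyl (2E,4S,5S,6R)-6-chloro-2,4-diethyl-5-hydroxyhept-2-enoate
Conditions: BF3·OEt2, CH2Cl2, −78 °C; aq. NaHCO3
Reagents that add atoms: none
Why: Vinylogous Mukaiyama aldol in which the fully substituted α-carbon forces γ-attack, the aldehyde is attacked anti to C–Cl (Cornforth / polar Felkin–Anh) to give 5,6-anti, and the open antiperiplanar transition state of the (3E)-dienolate gives 4,5-anti, so the chlorine center relays its configuration to C4 (S, the future C1) and the enoate returns as the E isomer.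

Step 5
Reactants: 7 2-(trimethylsilyl)ethyl (2E,4S,5S,6R)-6-chloro-2,4-diethyl-5-hydroxyhept-2-enoate
Product: 8 2-(trimethylsilyl)ethyl (2E,4S,6R)-6-chloro-2,4-diethyl-5-oxohept-2-enoate
Conditions: Dess–Martin periodinane, NaHCO3, CH2Cl2, 0 °C
Reagents that add atoms: none
Why: Dess–Martin oxidation under buffered, base-free conditions gives the ketone without epimerising C4 and turns C6–Cl into an α-keto leaving group whose configuration no longer matters.

Step 6
Reactants: 9 prop-2-yn-1-ol
Product: 10 (E)-3-iodo-2-methylprop-2-en-1-ol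
Conditions: Me3Al, (C5H5)2ZrCl2 (25 mol%), CH2Cl2, 0 °C to rt; I2, THF, −30 °C; aq. K2CO3
Reagents that add atoms: trimethylaluminium C[Al](C)C; iodine II
Why: Negishi carboalumination, in which zirconium-catalysed syn addition of Me–Al places the methyl on the internal alkyne carbon and iodine cleaves the C–Al bond with retention to give the E iodide.

Step 7
Reactants: 11 propyltriphenylphosphonium bromide
Product: 13 2-(triphenylphosphoranylidene)butanal, via propylidenetriphenylphosphorane 12 (not isolated)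
Conditions: nBuLi, THF, 0 °C; HCO2Et, 0 °C to rt
Reagents that add atoms: ethyl formate CCOC=O
Why: Deprotonation to the non-stabilised ylide and C-formylation with ethyl formate (acyl transfer, after which ethoxide removes the acidic α-proton) give the formyl-stabilised ylide.

Step 8
Reactants: 10 (E)-3-iodo-2-methylprop-2-en-1-ol; 13 2-(triphenylphosphoranylidene)butanal
Product: 15 (2E,4E)-2-ethyl-5-iodo-4-methylpenta-2,4-dienal, via (E)-3-iodo-2-methylprop-2-enal 14 (not isolated)
Conditions: MnO2, PhMe, 80 °C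
Reagents that add atoms: none
Why: Tandem allylic oxidation and Wittig olefination traps the volatile, light-sensitive iodoenal as it forms; the stabilised α-branched ylide gives the E trisubstituted enal and the vinyl iodide geometry is untouched.

Step 9
Reactants: 15 (2E,4E)-2-ethyl-5-iodo-4-methylpenta-2,4-dienal; 16 diethyl benzylphosphonate
Product: 17 [(1E,3E,5E)-3-ethyl-6-iodo-5-methylhexa-1,3,5-trien-1-yl]benzene
Conditions: NaN(SiMe3)2, THF, −78 to 0 °C
Reagents that add atoms: none
Why: Horner–Wadsworth–Emmons olefination with a benzyl phosphonate gives the E styrene and completes the all-E triene; the vinyl iodide cannot eliminate because the neighbouring carbon carries no hydrogen.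

Step 10
Reactants: 17 [(1E,3E,5E)-3-ethyl-6-iodo-5-methylhexa-1,3,5-trien-1-yl]benzene; 8 2-(trimethylsilyl)ethyl (2E,4S,6R)-6-chloro-2,4-diethyl-5-oxohept-2-enoate
Product: 20 2-(trimethylsilyl)ethyl (2E,4S,6S,7E,9E,11E)-2,4,10-triethyl-6,8-dimethyl-5-oxo-12-phenyldodeca-2,7,9,11-tetraenoate, via trienyllithium 18 (not isolated), via trienylzinc bromide 19 (not isolated)
Conditions: 17, tBuLi (2 equiv), Et2O, −78 °C; ZnBr2, THF; then 8, NiCl2(MeOCH2CH2OMe) (10 mol%), 2,2'-(propane-2,2-diyl)bis(4-phenyl-4,5-dihydrooxazole) (13 mol%, antipode giving 6S), NaI (0.5 equiv), DME/THF, −20 °C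
Reagents that add atoms: none
Why: Proposed new method: nickel-catalysed enantioconvergent Negishi alkenylation of an α-halo dialkyl ketone, in which low-valent nickel abstracts the halogen (chloride exchanged in situ for iodide) to give a planar α-keto radical that erases C6, the radical is captured by the chiral bis(oxazoline)nickel–alkenyl species and reductive elimination sets C6 as S under catalyst control with retention of the alkenyl geometry and without base, so C4 and the skipped diene survive and the α-carbon of the ketone acts as the electrophile toward a carbon nucleophile; the closest known reactions are nickel/bis(oxazoline)-catalysed stereoconvergent couplings of racemic α-bromoketones with arylzinc and alkenylzirconium reagents and of α-bromonitriles with alkenylzinc reagents.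

Step 11
Reactants: 20 2-(trimethylsilyl)ethyl (2E,4S,6S,7E,9E,11E)-2,4,10-triethyl-6,8-dimethyl-5-oxo-12-phenyldodeca-2,7,9,11-tetraenoate
Product: 21 2-(trimethylsilyl)ethyl (1S,3S,3aR,6S,7R,7aR)-1,6,7-triethyl-3,4-dimethyl-2-oxo-6-[(E)-2-phenylethenyl]-2,3,3a,6,7,7a-hexahydro-1H-indene-7-carboxylate
Conditions: PhMe (0.01 M), BHT, 80 °C
Reagents that add atoms: none
Why: Thermal intramolecular Diels–Alder reaction that closes both rings at once, in which the all-E geometry fixes the C3a/C6 and C7/C7a relationships, the ester-endo trans-fused transition state is favoured, and allylic 1,3-strain keeps the C4–H and C6–H of 20 in the planes of their alkenes so that both stereocenters select the same pair of faces and give (3aR,6S,7R,7aR).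

Step 12
Reactants: 21 2-(trimethylsilyl)ethyl (1S,3S,3aR,6S,7R,7aR)-1,6,7-triethyl-3,4-dimethyl-2-oxo-6-[(E)-2-phenylethenyl]-2,3,3a,6,7,7a-hexahydro-1H-indene-7-carboxylate
Product: 22 (1S,3S,3aR,6S,7R,7aR)-1,6,7-triethyl-3,4-dimethyl-2-oxo-6-[(E)-2-phenylethenyl]-2,3,3a,6,7,7a-hexahydro-1H-indene-7-carboxylic acid
Conditions: Bu4NF, THF, 0 °C to rt; aq. HCl (pH 3)
Reagents that add atoms: none
Why: Fluoride attacks silicon and the ester fragments by β-elimination to ethene and Me3SiF, which frees the acid without nucleophilic attack at the hindered carbonyl; the all-trans α-centers of the cyclopentanone are the thermodynamic ones and are not changed.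

**Compound list**

1 | (E)-2-ethylhex-2-enoic acid | CCC/C=C(CC)/C(=O)O | starting material
2 | 2-(trimethylsilyl)ethanol | C[Si](C)(C)CCO | starting material
3 | 2-(trimethylsilyl)ethyl (E)-2-ethylhex-2-enoate | CCC/C=C(CC)/C(=O)OCC[Si](C)(C)C | intermediate
4 | (3E)-2-ethyl-1-[2-(trimethylsilyl)ethoxy]-1-(trimethylsilyloxy)hexa-1,3-diene (ketene acetal geometry not controlled) | CC/C=C/C(CC)=C(O[Si](C)(C)C)OCC[Si](C)(C)C | intermediate
5 | propanal | CCC=O | starting material
6 | (R)-2-chloropropanal | C[C@@H](Cl)C=O | intermediate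
7 | 2-(trimethylsilyl)ethyl (2E,4S,5S,6R)-6-chloro-2,4-diethyl-5-hydroxyhept-2-enoate | CC[C@@H](/C=C(CC)/C(=O)OCC[Si](C)(C)C)[C@H](O)[C@@H](C)Cl | intermediate
8 | 2-(trimethylsilyl)ethyl (2E,4S,6R)-6-chloro-2,4-diethyl-5-oxohept-2-enoate | CC[C@@H](/C=C(CC)/C(=O)OCC[Si](C)(C)C)C(=O)[C@@H](C)Cl | intermediate
9 | prop-2-yn-1-ol | C#CCO | starting material
10 | (E)-3-iodo-2-methylprop-2-en-1-ol | OC/C(C)=C/I | intermediate
11 | propyltriphenylphosphonium bromide | CCC[P+](c1ccccc1)(c1ccccc1)c1ccccc1.[Br-] | starting material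
12 | propylidenetriphenylphosphorane | CCC=P(c1ccccc1)(c1ccccc1)c1ccccc1 | intermediate
13 | 2-(triphenylphosphoranylidene)butanal | CCC(C=O)=P(c1ccccc1)(c1ccccc1)c1ccccc1 | intermediate
14 | (E)-3-iodo-2-methylprop-2-enal | O=C/C(C)=C/I | intermediate
15 | (2E,4E)-2-ethyl-5-iodo-4-methylpenta-2,4-dienal | O=C/C(CC)=C/C(C)=C/I | intermediate
16 | diethyl benzylphosphonate | CCOP(=O)(Cc1ccccc1)OCC | starting material
17 | [(1E,3E,5E)-3-ethyl-6-iodo-5-methylhexa-1,3,5-trien-1-yl]benzene | I/C=C(C)/C=C(CC)/C=C/c1ccccc1 | intermediate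
18 | [(1E,3E,5E)-4-ethyl-2-methyl-6-phenylhexa-1,3,5-trien-1-yl]lithium | [Li]/C=C(C)/C=C(CC)/C=C/c1ccccc1 | intermediate
19 | bromo[(1E,3E,5E)-4-ethyl-2-methyl-6-phenylhexa-1,3,5-trien-1-yl]zinc | Br[Zn]/C=C(C)/C=C(CC)/C=C/c1ccccc1 | intermediate
20 | 2-(trimethylsilyl)ethyl (2E,4S,6S,7E,9E,11E)-2,4,10-triethyl-6,8-dimethyl-5-oxo-12-phenyldodeca-2,7,9,11-tetraenoate | CC[C@@H](/C=C(CC)/C(=O)OCC[Si](C)(C)C)C(=O)[C@@H](C)/C=C(C)/C=C(CC)/C=C/c1ccccc1 | intermediate
21 | 2-(trimethylsilyl)ethyl (1S,3S,3aR,6S,7R,7aR)-1,6,7-triethyl-3,4-dimethyl-2-oxo-6-[(E)-2-phenylethenyl]-2,3,3a,6,7,7a-hexahydro-1H-indene-7-carboxylate | CC[C@@H]1C(=O)[C@@H](C)[C@@H]2C(C)=C[C@@](/C=C/c3ccccc3)(CC)[C@](CC)(C(=O)OCC[Si](C)(C)C)[C@H]21 | intermediate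
22 | (1S,3S,3aR,6S,7R,7aR)-1,6,7-triethyl-3,4-dimethyl-2-oxo-6-[(E)-2-phenylethenyl]-2,3,3a,6,7,7a-hexahydro-1H-indene-7-carboxylic acid (CNP0178058.1) | CC[C@@H]1C(=O)[C@@H](C)[C@@H]2C(C)=C[C@@](/C=C/c3ccccc3)(CC)[C@](CC)(C(=O)O)[C@H]21 | target

**Step count**

Total: 12 steps. Longest linear sequence: 7 steps (steps 1, 2, 4, 5, 10, 11, 12).

**Three steps most likely to fail, with fallbacks**

Step 10 (nickel-catalysed enantioconvergent alkenylation). An α-halo dialkyl ketone with an acidic neighbouring C–H and a conjugated trienylzinc lies outside the tested range. Simple reduction of the halide, low enantioselectivity or radical addition to the polyene could intervene. The fallback moves the same kind of coupling to an electrophile class where alkenylzinc reagents are established and builds the ketone afterwards by an aldol. It sets out from 17 (converted to 19 as before) and from 4, and returns at 20. Trienylzinc 19 is coupled with racemic 2-bromopropanenitrile (NiCl2(MeOCH2CH2OMe), bis(oxazoline) ligand, THF, −78 °C) to give (2S,3E,5E,7E)-6-ethyl-2,4-dimethyl-8-phenylocta-3,5,7-trienenitrile F1. Reduction with iBu2AlH at −78 °C and mild hydrolysis gives (2S,3E,5E,7E)-6-ethyl-2,4-dimethyl-8-phenylocta-3,5,7-trienal F2. A vinylogous Mukaiyama aldol of F2 with dienolate 4 (BF3·OEt2, −78 °C; Felkin addition and anti simple selectivity) gives 2-(trimethylsilyl)ethyl (2E,4S,5R,6S,7E,9E,11E)-2,4,10-triethyl-5-hydroxy-6,8-dimethyl-12-phenyldodeca-2,7,9,11-tetraenoate F3. Buffered Dess–Martin oxidation of F3 gives 20.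

Step 4 (vinylogous aldol with chlorine-to-C4 relay). The C4 configuration depends on two substrate-controlled selectivities (Cornforth and anti). If either is modest, 20 carries its C4 epimer, which cyclises poorly in step 11. If only the sense of the simple selectivity is reversed, the S aldehyde from the other catalyst antipode gives the same 4S center. The fallback replaces substrate relay by catalyst control and introduces the halogen later. It sets out from 4 and returns at 8. Dienolate 4 and propanal 5 are combined under SiCl4 with a chiral bisphosphoramide Lewis-base catalyst (CH2Cl2, −78 °C) to give the anti adduct 2-(trimethylsilyl)ethyl (2E,4S,5R)-2,4-diethyl-5-hydroxyhept-2-enoate F4. Dess–Martin oxidation gives 2-(trimethylsilyl)ethyl (2E,4S)-2,4-diethyl-5-oxohept-2-enoate F5. Kinetic enolisation on the CH2 side (LiN(SiMe3)2, Me3SiCl, THF, −78 °C; the shielded tertiary C4–H is not removed) gives 2-(trimethylsilyl)ethyl (2E,4S)-2,4-diethyl-5-(trimethylsilyloxy)hepta-2,5-dienoate F6. Treatment of F6 with NCS gives 8 as a C6 epimer mixture, which is immaterial because step 10 erases C6.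

Step 11 (intramolecular Diels–Alder reaction). The β,γ-unsaturated ketone may isomerise into conjugation or epimerise before it cyclises, and cis-fused isomers may compete. The fallback runs the cycloaddition at the carbinol oxidation level, where C4 and C6 cannot enolise and the tether is sp3. It sets out from 20 and returns at 21. Reduction of 20 with NaBH4 and CeCl3·7H2O (MeOH, −40 °C; the enoate is untouched) gives 2-(trimethylsilyl)ethyl (2E,4S,6S,7E,9E,11E)-2,4,10-triethyl-5-hydroxy-6,8-dimethyl-12-phenyldodeca-2,7,9,11-tetraenoate as a C5 epimer mixture F7. Heating F7 (PhMe, BHT, 110 °C) gives 2-(trimethylsilyl)ethyl (1S,3S,3aR,6S,7R,7aR)-1,6,7-triethyl-2-hydroxy-3,4-dimethyl-6-[(E)-2-phenylethenyl]-2,3,3a,6,7,7a-hexahydro-1H-indene-7-carboxylate as a C2 epimer mixture F8. Dess–Martin oxidation of F8 gives 21.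

**Further compounds**

F1 | step 10 | (2S,3E,5E,7E)-6-ethyl-2,4-dimethyl-8-phenylocta-3,5,7-trienenitrile | N#C[C@@H](C)/C=C(C)/C=C(CC)/C=C/c1ccccc1
F2 | step 10 | (2S,3E,5E,7E)-6-ethyl-2,4-dimethyl-8-phenylocta-3,5,7-trienal | O=C[C@@H](C)/C=C(C)/C=C(CC)/C=C/c1ccccc1
F3 | step 10 | 2-(trimethylsilyl)ethyl (2E,4S,5R,6S,7E,9E,11E)-2,4,10-triethyl-5-hydroxy-6,8-dimethyl-12-phenyldodeca-2,7,9,11-tetraenoate | CC[C@@H](/C=C(CC)/C(=O)OCC[Si](C)(C)C)[C@H](O)[C@@H](C)/C=C(C)/C=C(CC)/C=C/c1ccccc1
F4 | step 4 | 2-(trimethylsilyl)ethyl (2E,4S,5R)-2,4-diethyl-5-hydroxyhept-2-enoate | CC[C@@H](/C=C(CC)/C(=O)OCC[Si](C)(C)C)[C@H](O)CC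
F5 | step 4 | 2-(trimethylsilyl)ethyl (2E,4S)-2,4-diethyl-5-oxohept-2-enoate | CC[C@@H](/C=C(CC)/C(=O)OCC[Si](C)(C)C)C(=O)CC
F6 | step 4 | 2-(trimethylsilyl)ethyl (2E,4S)-2,4-diethyl-5-(trimethylsilyloxy)hepta-2,5-dienoate | CC[C@@H](/C=C(CC)/C(=O)OCC[Si](C)(C)C)C(O[Si](C)(C)C)=CC
F7 | step 11 | 2-(trimethylsilyl)ethyl (2E,4S,6S,7E,9E,11E)-2,4,10-triethyl-5-hydroxy-6,8-dimethyl-12-phenyldodeca-2,7,9,11-tetraenoate (C5 epimer mixture) | CC[C@@H](/C=C(CC)/C(=O)OCC[Si](C)(C)C)C(O)[C@@H](C)/C=C(C)/C=C(CC)/C=C/c1ccccc1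
F8 | step 11 | 2-(trimethylsilyl)ethyl (1S,3S,3aR,6S,7R,7aR)-1,6,7-triethyl-2-hydroxy-3,4-dimethyl-6-[(E)-2-phenylethenyl]-2,3,3a,6,7,7a-hexahydro-1H-indene-7-carboxylate (C2 epimer mixture) | CC[C@@H]1C(O)[C@@H](C)[C@@H]2C(C)=C[C@@](/C=C/c3ccccc3)(CC)[C@](CC)(C(=O)OCC[Si](C)(C)C)[C@H]21
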